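**Strategy.** The seven-membered carbocycle is made by ring expansion of a tetrahydrofuran. An acyclic alkynol is cycloisomerised to a 2-methylene-5-alkenyltetrahydrofuran whose Claisen rearrangement bonds the exocyclic methylene carbon (C8) to the alkene terminus (C7). This closes the cycloheptene, relays the C5 carbinol configuration to C7, unveils the C9 oxygen as a ketone and leaves a C5=C6 alkene for anti-dioxygenation (lactone oxygen at C6, ester at C5). The feature exploited is the ring CH2 (C8) lying between the oxygenated carbon C9 and the lactone ring-fusion carbon C7, next to the vicinally oxygenated C5/C6 pair. The precursor is an (E)-allylic alcohol bearing a terminal alkyne, built from crotyl alcohol.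

Key step: step 8

Remark (locants used throughout, also for precursors): carbocycle C1 = quaternary carbinol carbon, C5 = CH–O(acyl), C6 = CH–O(lactone), C7 = ring-fusion CH, C8 = CH2, C9 = CHOH, C10 = CH(CH3); side chain C2 (C=O), C3, C4 (CHOH), C15; lactone ring O–C6–C7–C11–C12 with C13 = exocyclic CH2. The C1 ether configuration in 8–18 is free (C1 is later oxidised) and is chosen trans to the C10 methyl.

Step 1
Reactants: 1 (E)-but-2-en-1-ol
Product: 2 [(2S,3S)-3-methyloxiran-2-yl]methanol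
Conditions: Ti(OiPr)4 (cat.), L-(+)-diisopropyl tartrate (cat.), t-BuOOH, 4 Å molecular sieves, CH2Cl2, −20 °C
Reagents that add atoms: tert-butyl hydroperoxide CC(C)(C)OO
Why: Sharpless asymmetric epoxidation, in which the Ti(OiPr)4/L-(+)-tartrate complex delivers oxygen to one face of the (E)-allylic alcohol and should set both epoxide centres as (2S,3S).

Step 2
Reactants: 2 [(2S,3S)-3-methyloxiran-2-yl]methanol; 3 ethynyltrimethylsilane
Product: 6 (2R,3S)-3-methyl-5-(trimethylsilyl)pent-4-yne-1,2-diol, via lithium acetylide 4 (not isolated), via alkynylalane 5 (not isolated)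
Conditions: 3, n-BuLi, toluene, 0 °C; Et2AlCl; then 2, 0 °C → rt; aq. Rochelle salt
Reagents that add atoms: none
Why: Alkynylalane opening of a 2,3-epoxy alcohol, where the aluminium alkoxide delivers the alkynyl group to C3 with SN2 inversion, which should fix the syn methyl/oxygen pair (future C10 and C1) and give the 1,2-diol.

Step 3
Reactants: 6 (2R,3S)-3-methyl-5-(trimethylsilyl)pent-4-yne-1,2-diol
Product: 7 (4R)-2-(4-methoxyphenyl)-4-[(2S)-4-(trimethylsilyl)but-3-yn-2-yl]-1,3-dioxolane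
Conditions: 4-methoxybenzaldehyde dimethyl acetal, camphorsulfonic acid (cat.), CH2Cl2, rt
Reagents that add atoms: 4-methoxybenzaldehyde dimethyl acetal COC(OC)c1ccc(OC)cc1
Why: Acid-catalysed transacetalisation of the 1,2-diol to the five-membered 4-methoxybenzylidene acetal, whose acetal centre is lost in the next step.

Step 4
Reactants: 7 (4R)-2-(4-methoxyphenyl)-4-[(2S)-4-(trimethylsilyl)but-3-yn-2-yl]-1,3-dioxolane
Product: 8 (2R,3S)-2-[(4-methoxyphenyl)methoxy]-3-methyl-5-(trimethylsilyl)pent-4-yn-1-ol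
Conditions: i-Bu2AlH, CH2Cl2, −78 → 0 °C; aq. Rochelle salt
Reagents that add atoms: none
Why: Regioselective reductive opening of the benzylidene acetal, in which the aluminium hydride binds the less hindered primary oxygen and cleaves its C–O bond, leaving the PMB ether on the secondary oxygen.

Step 5
Reactants: 8 (2R,3S)-2-[(4-methoxyphenyl)methoxy]-3-methyl-5-(trimethylsilyl)pent-4-yn-1-ol
Product: 9 (2R,3S)-2-[(4-methoxyphenyl)methoxy]-3-methyl-5-(trimethylsilyl)pent-4-ynal
Conditions: Dess–Martin periodinane, NaHCO3, CH2Cl2, 0 °C → rt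
Reagents that add atoms: none
Why: Dess–Martin oxidation of the primary alcohol under buffered conditions that should not epimerise the α-alkoxy aldehyde.

Step 6
Reactants: 9 (2R,3S)-2-[(4-methoxyphenyl)methoxy]-3-methyl-5-(trimethylsilyl)pent-4-ynal; 10 tert-butyl(but-3-yn-1-yloxy)dimethylsilane
Product: 12 (5R,6R,7S)-1-[(tert-butyldimethylsilyl)oxy]-6-[(4-methoxyphenyl)methoxy]-7-methyl-9-(trimethylsilyl)nona-3,8-diyn-5-ol, via alkynylmagnesium bromide 11 (not isolated)
Conditions: 10, EtMgBr, THF, 0 °C → rt; then 9, MgBr2·OEt2, CH2Cl2, −78 °C; aq. NH4Cl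
Reagents that add atoms: none
Why: Cram-chelate-controlled alkynyl Grignard addition, in which magnesium bridges the aldehyde and α-PMB ether oxygens and the acetylide attacks the less hindered face, which should give the 1,2-syn propargylic alcohol (future C5).

Step 7
Reactants: 12 (5R,6R,7S)-1-[(tert-butyldimethylsilyl)oxy]-6-[(4-methoxyphenyl)methoxy]-7-methyl-9-(trimethylsilyl)nona-3,8-diyn-5-ol
Product: 14 (3E,5R,6R,7S)-1-[(tert-butyldimethylsilyl)oxy]-6-[(4-methoxyphenyl)methoxy]-7-methylnon-3-en-8-yn-5-ol, via silylated enynol 13 (not isolated)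
Conditions: NaAlH2(OCH2CH2OCH3)2, THF, 0 °C → rt; MeOH quench; then K2CO3, MeOH, rt
Reagents that add atoms: none
Why: Hydroxyl-directed trans-hydroalumination of the propargylic alcohol should give only the (E)-allylic alcohol, and methanolic K2CO3 then removes the C-silyl group (protodesilylation) without touching the O-silyl ether.

Step 8
Reactants: 14 (3E,5R,6R,7S)-1-[(tert-butyldimethylsilyl)oxy]-6-[(4-methoxyphenyl)methoxy]-7-methylnon-3-en-8-yn-5-ol
Product: 16 (2R,3S,6R)-6-{2-[(tert-butyldimethylsilyl)oxy]ethyl}-3-[(4-methoxyphenyl)methoxy]-2-methylcyclohept-4-en-1-one, via methylene tetrahydrofuran 15 (not isolated)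
Conditions: Ag2CO3 (10 mol %), toluene, 80 °C; filter through Celite; then 175 °C (sealed tube, base-washed glass)
Reagents that add atoms: none
Why: Ag2CO3 activates the terminal alkyne for anti 5-exo-dig attack of the C5 hydroxyl to give exocyclic enol ether 15, and on heating this allyl vinyl ether (C8=C9–O–C5–C6=C7) undergoes a [3,3]-sigmatropic Claisen shift that forms C7–C8, breaks C5–O and unveils the C9 ketone. The closest known reaction type is the tandem alkynol cycloisomerisation/Claisen ring expansion of 2-methylene-5-vinyltetrahydrofurans to cyclohept-4-enones. The tetrahydrofuran closes 5-exo-dig, and the cycloheptene is closed by the sigmatropic shift itself through a bridged chair-like transition state in which the C10–C1 unit spans C9 and C5, the only geometry the five-membered tether allows, which also makes the new C5=C6 bond cis. C7 is the only new stereocentre: with the (E)-alkene its side chain is equatorial in that chair, so the (R)-configuration at C5 is transferred to C7 and the side chain should end up cis to the C10 methyl and trans to the C1 ether, both of which are untouched. The step needs 5-exo over 6-endo cyclisation (terminal alkyne, Ag2CO3), no migration of the exocyclic double bond and no β-elimination of the C1 ether from the product (base-buffered, acid-free medium and removal of silver before heating).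

Step 9
Reactants: 16 (2R,3S,6R)-6-{2-[(tert-butyldimethylsilyl)oxy]ethyl}-3-[(4-methoxyphenyl)methoxy]-2-methylcyclohept-4-en-1-one
Product: 17 (1R,2S,3S,6R)-6-{2-[(tert-butyldimethylsilyl)oxy]ethyl}-3-[(4-methoxyphenyl)methoxy]-2-methylcyclohept-4-en-1-ol
Conditions: SmI2, MeOH, THF, 0 °C
Reagents that add atoms: none
Why: Single-electron ketone reduction through an equilibrating ketyl should give the more stable equatorial C9 alcohol, trans to the C10 methyl, and samarium chelation by the C1 ether oxygen favours the same face.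

Step 10
Reactants: 17 (1R,2S,3S,6R)-6-{2-[(tert-butyldimethylsilyl)oxy]ethyl}-3-[(4-methoxyphenyl)methoxy]-2-methylcyclohept-4-en-1-ol
Product: 18 tert-butyl{[(1R,2R,3S,6R)-6-{2-[(tert-butyldimethylsilyl)oxy]ethyl}-3-[(4-methoxyphenyl)methoxy]-2-methylcyclohept-4-en-1-yl]oxy}dimethylsilane
Conditions: TBSOTf, 2,6-lutidine, CH2Cl2, −78 → 0 °C
Reagents that add atoms: tert-butyldimethylsilyl trifluoromethanesulfonate CC(C)(C)[Si](C)(C)OS(=O)(=O)C(F)(F)F
Why: Silylation of the hindered secondary alcohol with the silyl triflate; no stereocentre is touched.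

Step 11
Reactants: 18 tert-butyl{[(1R,2R,3S,6R)-6-{2-[(tert-butyldimethylsilyl)oxy]ethyl}-3-[(4-methoxyphenyl)methoxy]-2-methylcyclohept-4-en-1-yl]oxy}dimethylsilane
Product: 20 (4R,6R,7S)-6-[(tert-butyldimethylsilyl)oxy]-4-{2-[(tert-butyldimethylsilyl)oxy]ethyl}-7-methylcyclohept-2-en-1-one, via allylic alcohol 19 (not isolated)
Conditions: DDQ (3 equiv), CH2Cl2/pH 7 buffer, 0 °C → rt
Reagents that add atoms: none
Why: Oxidative cleavage of the PMB ether by DDQ followed by DDQ dehydrogenation of the liberated allylic alcohol should give the enone in one flask, with the silyl ethers inert.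

Step 12
Reactants: 21 (2R)-pent-4-yn-2-ol
Product: 22 (2R)-4-iodopent-4-en-2-ol
Conditions: NaI, Me3SiCl, H2O, MeCN, rt
Reagents that add atoms: sodium iodide [Na+].[I-]
Why: Markovnikov hydroiodination of the terminal alkyne by HI generated in the flask gives the 2-iodo-1-alkene and leaves the carbinol centre untouched.

Step 13
Reactants: 22 (2R)-4-iodopent-4-en-2-ol
Product: 23 tert-butyl{[(2R)-4-iodopent-4-en-2-yl]oxy}dimethylsilane
Conditions: TBSCl, imidazole, DMF, rt
Reagents that add atoms: tert-butyldimethylsilyl chloride CC(C)(C)[Si](C)(C)Cl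
Why: Standard silylation of the secondary alcohol.

Step 14
Reactants: 20 (4R,6R,7S)-6-[(tert-butyldimethylsilyl)oxy]-4-{2-[(tert-butyldimethylsilyl)oxy]ethyl}-7-methylcyclohept-2-en-1-one; 23 tert-butyl{[(2R)-4-iodopent-4-en-2-yl]oxy}dimethylsilane
Product: 25 (1R,4R,6R,7S)-6-[(tert-butyldimethylsilyl)oxy]-4-{2-[(tert-butyldimethylsilyl)oxy]ethyl}-1-{(4R)-4-[(tert-butyldimethylsilyl)oxy]pent-1-en-2-yl}-7-methylcyclohept-2-en-1-ol, via alkenyllithium 24 (not isolated)
Conditions: 23, t-BuLi (2.1 equiv), Et2O, −78 °C; then 20, THF, −78 °C; aq. NH4Cl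
Reagents that add atoms: none
Why: Iodine–lithium exchange then 1,2-addition of the alkenyllithium to the enone carbonyl, where attack anti to the adjacent C10 methyl (the face also free of the C7 side chain) should set C1 with its hydroxyl cis to that methyl.

Step 15
Reactants: 25 (1R,4R,6R,7S)-6-[(tert-butyldimethylsilyl)oxy]-4-{2-[(tert-butyldimethylsilyl)oxy]ethyl}-1-{(4R)-4-[(tert-butyldimethylsilyl)oxy]pent-1-en-2-yl}-7-methylcyclohept-2-en-1-ol
Product: 26 (1R,4R,6R,7S)-6-[(tert-butyldimethylsilyl)oxy]-1-{(4R)-4-[(tert-butyldimethylsilyl)oxy]pent-1-en-2-yl}-4-(2-hydroxyethyl)-7-methylcyclohept-2-en-1-ol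
Conditions: HF·pyridine, pyridine, THF, 0 °C
Reagents that add atoms: none
Why: Buffered fluoride cleaves the primary silyl ether much faster than the two secondary ones (selective desilylation) and spares the acid-sensitive tertiary allylic alcohol.

Step 16
Reactants: 26 (1R,4R,6R,7S)-6-[(tert-butyldimethylsilyl)oxy]-1-{(4R)-4-[(tert-butyldimethylsilyl)oxy]pent-1-en-2-yl}-4-(2-hydroxyethyl)-7-methylcyclohept-2-en-1-ol
Product: 28 2-[(1S,4R,5S,6R)-6-[(tert-butyldimethylsilyl)oxy]-4-{(4R)-4-[(tert-butyldimethylsilyl)oxy]pent-1-en-2-yl}-4-hydroxy-5-methylcyclohept-2-en-1-yl]acetic acid, via aldehyde 27 (not isolated)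
Conditions: TEMPO (cat.), PhI(OAc)2, MeCN/pH 7 buffer, rt
Reagents that add atoms: water O
Why: Nitroxyl-catalysed oxidation takes the primary alcohol through the aldehyde hydrate to the acid, while the tertiary alcohol, alkenes and silyl ethers are inert.

Step 17
Reactants: 28 2-[(1S,4R,5S,6R)-6-[(tert-butyldimethylsilyl)oxy]-4-{(4R)-4-[(tert-butyldimethylsilyl)oxy]pent-1-en-2-yl}-4-hydroxy-5-methylcyclohept-2-en-1-yl]acetic acid
Product: 30 C1–C5 epoxy γ-lactone (side-chain alkene), via iodolactone 29 (not isolated)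
Conditions: I2, NaHCO3, MeCN, 0 °C (dark); Na2S2O3 wash; crude iodolactone, K2CO3, MeOH, 0 °C
Reagents that add atoms: none
Why: Iodolactonisation, in which the carboxylate tethered at C7 can only open the iodonium ion at C6 from its own face (5-exo, anti addition), sets the cis-fused lactone oxygen at C6 with iodine at C5 trans to it, and K2CO3 then lets the C1 alkoxide displace the iodide (intramolecular SN2) to give the epoxide on the face of the lactone oxygen.

Step 18
Reactants: 30 C1–C5 epoxy γ-lactone (side-chain alkene)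
Product: 34 α-methylene epoxy γ-lactone, via lithium enolate 31 (not isolated), via Mannich base 32 (not isolated), via ammonium iodide 33 (not isolated)
Conditions: LiN(i-Pr)2, THF, −78 °C; dimethylmethylideneammonium iodide, −78 °C → rt; then MeI, rt; aq. NaHCO3
Reagents that add atoms: dimethylmethylideneammonium iodide (Eschenmoser's salt) C=[N+](C)C.[I-]
Why: α-Methylenation of the lactone by Mannich reaction of its lithium enolate, N-methylation and Hofmann-type elimination, on a substrate that has no other acidic C–H or O–H.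

Step 19
Reactants: 34 α-methylene epoxy γ-lactone
Product: 36 C2 ketone (α,β-epoxy ketone), via diol 35 (not isolated)
Conditions: OsO4 (2 mol %), NaIO4, 2,6-lutidine, dioxane/H2O, rt
Reagents that add atoms: osmium tetroxide O=[Os](=O)(=O)=O; sodium periodate [Na+].[O-]I(=O)(=O)=O
Why: Lemieux–Johnson cleavage, in which electrophilic OsO4 dihydroxylates the electron-rich 1,1-dialkyl alkene much faster than the conjugated methylene lactone and periodate cleaves the diol to the C2 ketone (C1 has no free hydroxyl, so only the terminal carbon is lost).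

Step 20
Reactants: 36 C2 ketone (α,β-epoxy ketone); 37 (2S)-2-methylbutanoic acid
Product: 38 (3aS,5R,6S,7S,8S,8aR)-5-[(tert-butyldimethylsilyl)oxy]-7-{(3R)-3-[(tert-butyldimethylsilyl)oxy]butanoyl}-7-hydroxy-6-methyl-3-methylidene-2-oxooctahydro-2H-cyclohepta[b]furan-8-yl (2S)-2-methylbutanoate
Conditions: 37 (5 equiv), Cs2CO3 (1 equiv), DMF, 70 °C
Reagents that add atoms: none
Why: Carboxylate opening of the α,β-epoxy ketone by SN2 attack at the secondary carbon C5 (C1 is quaternary and deactivated by the adjacent ketone) with inversion, which should place the ester trans to the lactone oxygen and leave the tertiary C1 hydroxyl with retained configuration.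

Step 21
Reactants: 38 (3aS,5R,6S,7S,8S,8aR)-5-[(tert-butyldimethylsilyl)oxy]-7-{(3R)-3-[(tert-butyldimethylsilyl)oxy]butanoyl}-7-hydroxy-6-methyl-3-methylidene-2-oxooctahydro-2H-cyclohepta[b]furan-8-yl (2S)-2-methylbutanoate
Product: 39 (3aS,5R,6S,7S,8S,8aR)-5,7-dihydroxy-7-[(3R)-3-hydroxybutanoyl]-6-methyl-3-methylidene-2-oxooctahydro-2H-cyclohepta[b]furan-8-yl (2S)-2-methylbutanoate
Conditions: HF (48 % aq.), MeCN, 0 °C → rt
Reagents that add atoms: none
Why: Global desilylation of the two secondary silyl ethers under conditions that should spare the ester, lactone, methylene lactone and β-hydroxy ketone.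

**Compound list**

1 | (E)-but-2-en-1-ol | C/C=C/CO | starting material
2 | [(2S,3S)-3-methyloxiran-2-yl]methanol | C[C@@H]1O[C@H]1CO | intermediate
3 | ethynyltrimethylsilane | C#C[Si](C)(C)C | starting material
4 | lithium (trimethylsilyl)acetylide | [Li]C#C[Si](C)(C)C | intermediate
5 | diethyl[(trimethylsilyl)ethynyl]aluminium | CC[Al](CC)C#C[Si](C)(C)C | intermediate
6 | (2R,3S)-3-methyl-5-(trimethylsilyl)pent-4-yne-1,2-diol | C[Si](C)(C)C#C[C@H](C)[C@@H](O)CO | intermediate
7 | (4R)-2-(4-methoxyphenyl)-4-[(2S)-4-(trimethylsilyl)but-3-yn-2-yl]-1,3-dioxolane (both acetal epimers) | C[Si](C)(C)C#C[C@H](C)[C@@H]1COC(c2ccc(OC)cc2)O1 | intermediate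
8 | (2R,3S)-2-[(4-methoxyphenyl)methoxy]-3-methyl-5-(trimethylsilyl)pent-4-yn-1-ol | C[Si](C)(C)C#C[C@H](C)[C@@H](OCc1ccc(OC)cc1)CO | intermediate
9 | (2R,3S)-2-[(4-methoxyphenyl)methoxy]-3-methyl-5-(trimethylsilyl)pent-4-ynal | C[Si](C)(C)C#C[C@H](C)[C@@H](OCc1ccc(OC)cc1)C=O | intermediate
10 | tert-butyl(but-3-yn-1-yloxy)dimethylsilane | C#CCCO[Si](C)(C)C(C)(C)C | starting material
11 | {4-[(tert-butyldimethylsilyl)oxy]but-1-yn-1-yl}magnesium bromide | Br[Mg]C#CCCO[Si](C)(C)C(C)(C)C | intermediate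
12 | (5R,6R,7S)-1-[(tert-butyldimethylsilyl)oxy]-6-[(4-methoxyphenyl)methoxy]-7-methyl-9-(trimethylsilyl)nona-3,8-diyn-5-ol | C[Si](C)(C)C#C[C@H](C)[C@@H](OCc1ccc(OC)cc1)[C@H](O)C#CCCO[Si](C)(C)C(C)(C)C | intermediate
13 | (3E,5R,6R,7S)-1-[(tert-butyldimethylsilyl)oxy]-6-[(4-methoxyphenyl)methoxy]-7-methyl-9-(trimethylsilyl)non-3-en-8-yn-5-ol | C[Si](C)(C)C#C[C@H](C)[C@@H](OCc1ccc(OC)cc1)[C@H](O)/C=C/CCO[Si](C)(C)C(C)(C)C | intermediate
14 | (3E,5R,6R,7S)-1-[(tert-butyldimethylsilyl)oxy]-6-[(4-methoxyphenyl)methoxy]-7-methylnon-3-en-8-yn-5-ol | C#C[C@H](C)[C@@H](OCc1ccc(OC)cc1)[C@H](O)/C=C/CCO[Si](C)(C)C(C)(C)C | intermediate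
15 | tert-butyl{[(3E)-4-[(2R,3R,4R)-3-[(4-methoxyphenyl)methoxy]-4-methyl-5-methylideneoxolan-2-yl]but-3-en-1-yl]oxy}dimethylsilane | C=C1O[C@H](/C=C/CCO[Si](C)(C)C(C)(C)C)[C@H](OCc2ccc(OC)cc2)[C@H]1C | intermediate
16 | (2R,3S,6R)-6-{2-[(tert-butyldimethylsilyl)oxy]ethyl}-3-[(4-methoxyphenyl)methoxy]-2-methylcyclohept-4-en-1-one | O=C1[C@H](C)[C@@H](OCc2ccc(OC)cc2)C=C[C@H](CCO[Si](C)(C)C(C)(C)C)C1 | intermediate
17 | (1R,2S,3S,6R)-6-{2-[(tert-butyldimethylsilyl)oxy]ethyl}-3-[(4-methoxyphenyl)methoxy]-2-methylcyclohept-4-en-1-ol | O[C@H]1[C@H](C)[C@@H](OCc2ccc(OC)cc2)C=C[C@H](CCO[Si](C)(C)C(C)(C)C)C1 | intermediate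
18 | tert-butyl{[(1R,2R,3S,6R)-6-{2-[(tert-butyldimethylsilyl)oxy]ethyl}-3-[(4-methoxyphenyl)methoxy]-2-methylcyclohept-4-en-1-yl]oxy}dimethylsilane | CC(C)(C)[Si](C)(C)O[C@H]1[C@H](C)[C@@H](OCc2ccc(OC)cc2)C=C[C@H](CCO[Si](C)(C)C(C)(C)C)C1 | intermediate
19 | (1S,4R,6R,7R)-6-[(tert-butyldimethylsilyl)oxy]-4-{2-[(tert-butyldimethylsilyl)oxy]ethyl}-7-methylcyclohept-2-en-1-ol | CC(C)(C)[Si](C)(C)O[C@H]1[C@H](C)[C@@H](O)C=C[C@H](CCO[Si](C)(C)C(C)(C)C)C1 | intermediate
20 | (4R,6R,7S)-6-[(tert-butyldimethylsilyl)oxy]-4-{2-[(tert-butyldimethylsilyl)oxy]ethyl}-7-methylcyclohept-2-en-1-one | CC(C)(C)[Si](C)(C)O[C@H]1[C@H](C)C(=O)C=C[C@H](CCO[Si](C)(C)C(C)(C)C)C1 | intermediate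
21 | (2R)-pent-4-yn-2-ol | C#CC[C@@H](C)O | starting material
22 | (2R)-4-iodopent-4-en-2-ol | C=C(I)C[C@@H](C)O | intermediate
23 | tert-butyl{[(2R)-4-iodopent-4-en-2-yl]oxy}dimethylsilane | C=C(I)C[C@@H](C)O[Si](C)(C)C(C)(C)C | intermediate
24 | {(4R)-4-[(tert-butyldimethylsilyl)oxy]pent-1-en-2-yl}lithium | [Li]C(=C)C[C@@H](C)O[Si](C)(C)C(C)(C)C | intermediate
25 | (1R,4R,6R,7S)-6-[(tert-butyldimethylsilyl)oxy]-4-{2-[(tert-butyldimethylsilyl)oxy]ethyl}-1-{(4R)-4-[(tert-butyldimethylsilyl)oxy]pent-1-en-2-yl}-7-methylcyclohept-2-en-1-ol | CC(C)(C)[Si](C)(C)O[C@H]1[C@H](C)[C@@](O)(C(=C)C[C@@H](C)O[Si](C)(C)C(C)(C)C)C=C[C@H](CCO[Si](C)(C)C(C)(C)C)C1 | intermediate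
26 | (1R,4R,6R,7S)-6-[(tert-butyldimethylsilyl)oxy]-1-{(4R)-4-[(tert-butyldimethylsilyl)oxy]pent-1-en-2-yl}-4-(2-hydroxyethyl)-7-methylcyclohept-2-en-1-ol | CC(C)(C)[Si](C)(C)O[C@H]1[C@H](C)[C@@](O)(C(=C)C[C@@H](C)O[Si](C)(C)C(C)(C)C)C=C[C@H](CCO)C1 | intermediate
27 | 2-[(1S,4R,5S,6R)-6-[(tert-butyldimethylsilyl)oxy]-4-{(4R)-4-[(tert-butyldimethylsilyl)oxy]pent-1-en-2-yl}-4-hydroxy-5-methylcyclohept-2-en-1-yl]acetaldehyde | CC(C)(C)[Si](C)(C)O[C@H]1[C@H](C)[C@@](O)(C(=C)C[C@@H](C)O[Si](C)(C)C(C)(C)C)C=C[C@H](CC=O)C1 | intermediate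
28 | 2-[(1S,4R,5S,6R)-6-[(tert-butyldimethylsilyl)oxy]-4-{(4R)-4-[(tert-butyldimethylsilyl)oxy]pent-1-en-2-yl}-4-hydroxy-5-methylcyclohept-2-en-1-yl]acetic acid | CC(C)(C)[Si](C)(C)O[C@H]1[C@H](C)[C@@](O)(C(=C)C[C@@H](C)O[Si](C)(C)C(C)(C)C)C=C[C@H](CC(=O)O)C1 | intermediate
29 | iodolactone: cis-fused γ-lactone (O on C6, CH2 on C7); iodine on C5 trans to the lactone oxygen; free tertiary C1–OH cis to the lactone oxygen; C9 and C4 O-TBS; side-chain 1,1-disubstituted alkene | CC(C)(C)[Si](C)(C)O[C@H]1[C@H](C)[C@@](O)(C(=C)C[C@@H](C)O[Si](C)(C)C(C)(C)C)[C@@H](I)[C@@H]2OC(=O)C[C@@H]2C1 | intermediate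
30 | epoxy lactone: as 29 but with a C1–O–C5 epoxide on the face of the lactone oxygen in place of I and OH | CC(C)(C)[Si](C)(C)O[C@H]1[C@H](C)[C@]3(C(=C)C[C@@H](C)O[Si](C)(C)C(C)(C)C)O[C@@H]3[C@@H]2OC(=O)C[C@@H]2C1 | intermediate
31 | lithium enolate of lactone 30 | CC(C)(C)[Si](C)(C)O[C@H]1[C@H](C)[C@]3(C(=C)C[C@@H](C)O[Si](C)(C)C(C)(C)C)O[C@@H]3[C@@H]2OC(O[Li])=C[C@@H]2C1 | intermediate
32 | Mannich base: 30 with CH2N(CH3)2 on C11 (both C11 epimers) | CC(C)(C)[Si](C)(C)O[C@H]1[C@H](C)[C@]3(C(=C)C[C@@H](C)O[Si](C)(C)C(C)(C)C)O[C@@H]3[C@@H]2OC(=O)C(CN(C)C)[C@@H]2C1 | intermediate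
33 | trimethylammonium iodide of 32 | CC(C)(C)[Si](C)(C)O[C@H]1[C@H](C)[C@]3(C(=C)C[C@@H](C)O[Si](C)(C)C(C)(C)C)O[C@@H]3[C@@H]2OC(=O)C(C[N+](C)(C)C)[C@@H]2C1.[I-] | intermediate
34 | α-methylene epoxy lactone: 30 with C11=C13H2 | CC(C)(C)[Si](C)(C)O[C@H]1[C@H](C)[C@]3(C(=C)C[C@@H](C)O[Si](C)(C)C(C)(C)C)O[C@@H]3[C@@H]2OC(=O)C(=C)[C@@H]2C1 | intermediate
35 | side-chain 1,2-diol of 34 (both C2 epimers) | CC(C)(C)[Si](C)(C)O[C@H]1[C@H](C)[C@]3(C(O)(CO)C[C@@H](C)O[Si](C)(C)C(C)(C)C)O[C@@H]3[C@@H]2OC(=O)C(=C)[C@@H]2C1 | intermediate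
36 | epoxy ketone: 34 with the side-chain alkene replaced by the C2 ketone, i.e. (3R)-3-[(tert-butyldimethylsilyl)oxy]butanoyl on C1 | CC(C)(C)[Si](C)(C)O[C@H]1[C@H](C)[C@]3(C(=O)C[C@@H](C)O[Si](C)(C)C(C)(C)C)O[C@@H]3[C@@H]2OC(=O)C(=C)[C@@H]2C1 | intermediate
37 | (2S)-2-methylbutanoic acid | CC[C@H](C)C(=O)O | starting material
38 | (3aS,5R,6S,7S,8S,8aR)-5-[(tert-butyldimethylsilyl)oxy]-7-{(3R)-3-[(tert-butyldimethylsilyl)oxy]butanoyl}-7-hydroxy-6-methyl-3-methylidene-2-oxooctahydro-2H-cyclohepta[b]furan-8-yl (2S)-2-methylbutanoate | CC(C)(C)[Si](C)(C)O[C@H]1[C@H](C)[C@@](O)(C(=O)C[C@@H](C)O[Si](C)(C)C(C)(C)C)[C@@H](OC(=O)[C@@H](C)CC)[C@@H]2OC(=O)C(=C)[C@@H]2C1 | intermediate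
39 | (3aS,5R,6S,7S,8S,8aR)-5,7-dihydroxy-7-[(3R)-3-hydroxybutanoyl]-6-methyl-3-methylidene-2-oxooctahydro-2H-cyclohepta[b]furan-8-yl (2S)-2-methylbutanoate | O[C@H]1[C@H](C)[C@@](O)(C(=O)C[C@@H](C)O)[C@@H](OC(=O)[C@@H](C)CC)[C@@H]2OC(=O)C(=C)[C@@H]2C1 | target

**Total step count:** 21. **Longest linear sequence:** 19 (steps 1–11 and 14–21; steps 12–13 make side-chain reagent 23).

**Steps most likely to fail**

Step 8. The unactivated exocyclic enol ether may isomerise to the endocyclic isomer or hydrolyse. The strained bridged transition state, which also carries the C1 ether on its concave side, may need temperatures at which the β-alkoxy ketone loses 4-methoxybenzyl alcohol. Fallback, setting out from 14 and returning at 16: oxidative methoxycarbonylation of the terminal alkyne (PdCl2, CuCl2, NaOAc, CO, MeOH) should give methyl (4S,5R,6R,7E)-10-[(tert-butyldimethylsilyl)oxy]-6-hydroxy-5-[(4-methoxyphenyl)methoxy]-4-methyldec-7-en-2-ynoate F1. Catalytic DBU then closes the hydroxyl onto the ynoate (5-exo-dig oxa-Michael) to the conjugated, isolable alkylidene tetrahydrofuran ester F2. Its rearrangement, thermally in toluene or by ionisation and recombination with zerovalent palladium, Pd(PPh3)4, still forms C7–C8 and gives the C8 methoxycarbonyl ketone F3. Krapcho dealkoxycarbonylation (LiCl, wet DMSO, 140 °C) returns to 16.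

Step 14. Addition to enone 20 may show poor facial selectivity, or the organolithium may enolise the enone instead of adding. Fallback, setting out from 17 and returning at 25: DDQ on the unsilylated alcohol gives (4R,6R,7S)-4-{2-[(tert-butyldimethylsilyl)oxy]ethyl}-6-hydroxy-7-methylcyclohept-2-en-1-one F4. The alkenylmagnesium reagent made from 23 (t-BuLi, then MgBr2, excess) is then bound by the C9 alkoxide and delivered to the carbonyl face syn to it, which is the required face (alkoxide-directed addition). This gives (1R,4R,6R,7S)-4-{2-[(tert-butyldimethylsilyl)oxy]ethyl}-1-{(4R)-4-[(tert-butyldimethylsilyl)oxy]pent-1-en-2-yl}-7-methylcyclohept-2-ene-1,6-diol F5. Selective silylation of its secondary C9 hydroxyl (TBSOTf, 2,6-lutidine, −78 °C) returns to 25.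

Step 20. Carboxylate attack at the hindered C5 of the epoxy ketone may be too slow, so that conjugate addition to the methylene lactone or β-elimination of the C4 silyl ether competes. Fallback, setting out from 36 and returning at 38: acid-catalysed hydrolytic opening (dilute HClO4, THF/H2O, 0 °C), in which water attacks C5 anti to the epoxide oxygen, gives the C5-hydroxy C1-hydroxy diol F6. Carbodiimide esterification of its secondary C5 hydroxyl with 37 (EDC, DMAP, CH2Cl2, 0 °C) returns to 38.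

**Further compounds**

F1 | step 8 | methyl (4S,5R,6R,7E)-10-[(tert-butyldimethylsilyl)oxy]-6-hydroxy-5-[(4-methoxyphenyl)methoxy]-4-methyldec-7-en-2-ynoate | COC(=O)C#C[C@H](C)[C@@H](OCc1ccc(OC)cc1)[C@H](O)/C=C/CCO[Si](C)(C)C(C)(C)C
F2 | step 8 | methyl 2-[(3R,4R,5R)-5-{(1E)-4-[(tert-butyldimethylsilyl)oxy]but-1-en-1-yl}-4-[(4-methoxyphenyl)methoxy]-3-methyloxolan-2-ylidene]acetate (either alkylidene geometry) | COC(=O)C=C1O[C@H](/C=C/CCO[Si](C)(C)C(C)(C)C)[C@H](OCc2ccc(OC)cc2)[C@H]1C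
F3 | step 8 | C8 methoxycarbonyl derivative of ketone 16 (β-keto ester, both C8 epimers) | O=C1[C@H](C)[C@@H](OCc2ccc(OC)cc2)C=C[C@H](CCO[Si](C)(C)C(C)(C)C)C1C(=O)OC
F4 | step 14 | (4R,6R,7S)-4-{2-[(tert-butyldimethylsilyl)oxy]ethyl}-6-hydroxy-7-methylcyclohept-2-en-1-one | O[C@H]1[C@H](C)C(=O)C=C[C@H](CCO[Si](C)(C)C(C)(C)C)C1
F5 | step 14 | (1R,4R,6R,7S)-4-{2-[(tert-butyldimethylsilyl)oxy]ethyl}-1-{(4R)-4-[(tert-butyldimethylsilyl)oxy]pent-1-en-2-yl}-7-methylcyclohept-2-ene-1,6-diol | O[C@H]1[C@H](C)[C@@](O)(C(=C)C[C@@H](C)O[Si](C)(C)C(C)(C)C)C=C[C@H](CCO[Si](C)(C)C(C)(C)C)C1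
F6 | step 20 | C5-hydroxy analogue of 38 (free secondary C5–OH trans to the lactone oxygen, tertiary C1–OH, both silyl ethers kept) | CC(C)(C)[Si](C)(C)O[C@H]1[C@H](C)[C@@](O)(C(=O)C[C@@H](C)O[Si](C)(C)C(C)(C)C)[C@@H](O)[C@@H]2OC(=O)C(=C)[C@@H]2C1
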